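**Retrosynthetic overview** (isochromene numbering of the target: C1, O2, C3, C4, C4a, C5–C8, C8a)
1. Target 23 ⇐ desilylation of 22; the pyran ring is closed last by 6-endo oxa-Michael addition of the C1 hydroxyl to the ynenone formed by Sonogashira coupling of chloroenone 16 with enynoic acid 20.
2. 16 ⇐ acyclic epoxy chloro-ynone 15: Cp2TiCl opens the oxirane to the C8a radical, which closes the carbocycle 6-endo onto the ynone (forms C4a–C8a, sets C8a, frees the C1 hydroxyl, keeps a vinyl chloride for the coupling).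
3. 15 ⇐ ester 12 + LiC≡CCl; 12 ⇐ epoxy diol 6 + orsellinoyl chloride 11 (arene built from two methyl acetoacetates).
4. 6 ⇐ methyl propanoate + acrolein: aldol, Sharpless kinetic resolution (C8), dianion hydroxylation (C7), directed epoxidation.
5. Ring order: benzene ring (side branch) → cyclohexenone (radical step) → pyran (last).

Assumption: the oxirane carbon of 6, 12 and 15 is carried as a mixture of epimers and written without configuration, because it becomes the planar radical centre in step 10; TBS = tert-butyldimethylsilyl, "aroyl" = 2,4-bis(TBS-oxy)-6-methylbenzoyl.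

Step 1
Reactants: 1 methyl propanoate; 2 acrolein
Product: 3 methyl 3-hydroxy-2-methylpent-4-enoate (racemic; syn/anti mixture)
Conditions: LiN(iPr)2, THF, −78 °C; then 2, −78 °C; aq. NH4Cl
Reagents that add atoms: none
Why: Aldol addition of the lithium ester enolate (1,2-addition to the enal at −78 °C); neither new centre needs control, since C3 is resolved in step 2 and C2 is re-set in step 3.

Step 2
Reactants: 3 methyl 3-hydroxy-2-methylpent-4-enoate
Product: 4 methyl (2RS,3S)-3-hydroxy-2-methylpent-4-enoate (recovered alcohol)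
Conditions: Ti(OiPr)4 (10 mol%), L-(+)-diisopropyl tartrate (15 mol%), t-BuOOH (0.6 equiv), 4 Å MS, CH2Cl2, −20 °C, to about 60% conversion
Reagents that add atoms: none
Why: Sharpless kinetic resolution of a vinyl carbinol: with the L-(+)-tartrate the (3R)-alcohol is epoxidised fast and the (3S)-alcohol is recovered in high ee (at most 50% yield), which fixes C8 of the target.

Step 3
Reactants: 4 methyl (2RS,3S)-3-hydroxy-2-methylpent-4-enoate
Product: 5 methyl (2S,3S)-2,3-dihydroxy-2-methylpent-4-enoate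
Conditions: LiN(iPr)2 (2.3 equiv), THF, −78 → −20 °C; (camphorsulfonyl)oxaziridine, −78 °C; aq. NH4Cl
Reagents that add atoms: (camphorsulfonyl)oxaziridine (either enantiomer), CC1(C)C2CCC13CS(=O)(=O)N4OC34C2
Why: Fráter–Seebach-type reaction of the chelated alkoxide–enolate dianion with an electrophilic oxygen donor (Davis oxidation); oxygen enters anti to the C3 hydroxyl, giving the (2S,3S) diol that corresponds to the cis C7/C8 diol of the target.

Step 4
Reactants: 5 methyl (2S,3S)-2,3-dihydroxy-2-methylpent-4-enoate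
Product: 6 methyl (2S,3S)-2,3-dihydroxy-2-methyl-3-(oxiran-2-yl)propanoate (both oxirane epimers)
Conditions: VO(acac)2 (5 mol%), t-BuOOH, CH2Cl2, 0 → 25 °C
Reagents that add atoms: tert-butyl hydroperoxide, CC(C)(C)OO
Why: Hydroxyl-directed vanadium-catalysed epoxidation of the allylic alcohol; the new oxirane centre is irrelevant because it is destroyed in step 10.

Step 5
Reactants: 7 methyl acetoacetate (two molecules)
Product: 8 methyl orsellinate (methyl 2,4-dihydroxy-6-methylbenzoate)
Conditions: NaH (1.05 equiv), THF, 0 °C; n-BuLi (1.0 equiv), 0 °C; reflux, 16 h; aq. HCl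
Reagents that add atoms: none
Why: Biomimetic self-condensation of the acetoacetate dianion: Claisen acylation at the γ-carbon gives a 3,5,7-trioxooctanoate that closes by intramolecular aldol condensation and aromatises.

Step 6
Reactants: 8 methyl orsellinate
Product: 9 orsellinic acid (2,4-dihydroxy-6-methylbenzoic acid)
Conditions: KOH (6 M aq.), 25–40 °C, N2, 48 h; HCl to pH 2 at 0 °C
Reagents that add atoms: potassium hydroxide, [K+].[OH-]
Why: Saponification of the hindered, phenoxide-deactivated ester; acidification is done cold because the acid decarboxylates on heating.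

Step 7
Reactants: 9 orsellinic acid
Product: 10 tert-butyldimethylsilyl 2,4-bis(tert-butyldimethylsilyloxy)-6-methylbenzoate
Conditions: t-BuMe2SiCl (3.5 equiv), imidazole, DMF, 25 °C
Reagents that add atoms: tert-butyldimethylsilyl chloride, CC(C)(C)[Si](C)(C)Cl
Why: Silylation of both phenols and the acid; the silyl ester is the substrate for neutral acid chloride formation in step 8.

Step 8
Reactants: 10 tert-butyldimethylsilyl 2,4-bis(tert-butyldimethylsilyloxy)-6-methylbenzoate; 6 methyl (2S,3S)-2,3-dihydroxy-2-methyl-3-(oxiran-2-yl)propanoate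
Product: 12 methyl (2S,3S)-3-(aroyloxy)-2-hydroxy-2-methyl-3-(oxiran-2-yl)propanoate, via aroyl chloride 11 (not isolated)
Conditions: (COCl)2, DMF (cat.), CH2Cl2, 0 → 25 °C; then 6, Et3N, DMAP, CH2Cl2, 0 → 35 °C
Reagents that add atoms: none
Why: Silyl ester to acid chloride with oxalyl chloride/DMF under neutral conditions (Wissner), then DMAP-catalysed acylation of the secondary hydroxyl with retention at C8 (the tertiary hydroxyl does not react).

Step 9
Reactants: 12 methyl (2S,3S)-3-(aroyloxy)-2-hydroxy-2-methyl-3-(oxiran-2-yl)propanoate; 13 cis-1,2-dichloroethene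
Product: 15 (1S,2S)-5-chloro-2-hydroxy-2-methyl-1-(oxiran-2-yl)-3-oxopent-4-yn-1-yl 2,4-bis(TBS-oxy)-6-methylbenzoate, via lithium chloroacetylide 14 (not isolated)
Conditions: 13, MeLi (2.0 equiv), Et2O, 0 °C; 12, LiN(SiMe3)2 (1.0 equiv), THF, −78 °C; add 14 (1.5 equiv), −78 → −40 °C; AcOH, −78 °C
Reagents that add atoms: none
Why: Acetylide acylation (addition–elimination at the methyl ester); the neighbouring lithium alkoxide chelates the tetrahedral adduct and prevents a second addition, the ester has no α-hydrogen, and the 2,6-disubstituted aryl ester is too hindered to react.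

Step 10
Reactants: 15 (1S,2S)-5-chloro-2-hydroxy-2-methyl-1-(oxiran-2-yl)-3-oxopent-4-yn-1-yl 2,4-bis(TBS-oxy)-6-methylbenzoate
Product: 16 (1S,2S,6S)-5-chloro-2-hydroxy-6-(hydroxymethyl)-2-methyl-3-oxocyclohex-4-en-1-yl 2,4-bis(TBS-oxy)-6-methylbenzoate
Conditions: Cp2TiCl2 (20 mol%), Mn, 2,4,6-collidine·HCl, THF (0.01 M, slow addition of 15), 25 °C
Reagents that add atoms: none
Why: Proposed new method: Cp2TiCl (trivalent titanium, from Cp2TiCl2 and Mn) opens the oxirane homolytically at the more substituted carbon (Nugent–RajanBabu) to the secondary C8a radical with a titanium alkoxide on C1; this nucleophilic radical adds to the electrophilic β-carbon of the chloro-ynone in a polarity-matched 6-endo-dig closure (5-exo would require attack at the α-carbon), the vinyl radical is reduced and protonated, and C8a is set trans to the C8 ester because both substituents are pseudo-equatorial in the chair-like transition state; closest known chemistry is Cp2TiCl-mediated epoxide–alkyne/enone radical cyclization and the 6-endo closure of alkyl radicals onto vinyl ketones with an in-chain carbonyl.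

Step 11
Reactants: 17 (E)-3-iodoacrylic acid; 18 ethynyltrimethylsilane
Product: 20 (E)-pent-2-en-4-ynoic acid, via silylated enynoic acid 19 (not isolated)
Conditions: PdCl2(PPh3)2 (2 mol%), CuI (4 mol%), Et3N, THF, 25 °C; then K2CO3, MeOH, 25 °C; aq. HCl
Reagents that add atoms: none
Why: Sonogashira coupling with retention of the (E)-alkene, then base-mediated C–Si cleavage.

Step 12
Reactants: 16 (1S,2S,6S)-5-chloro-2-hydroxy-6-(hydroxymethyl)-2-methyl-3-oxocyclohex-4-en-1-yl 2,4-bis(TBS-oxy)-6-methylbenzoate; 20 (E)-pent-2-en-4-ynoic acid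
Product: 22 pinophilin G bis-TBS ether, via enynone 21 (not isolated)
Conditions: PdCl2(PPh3)2 (5 mol%), CuI (10 mol%), Et3N, THF, 25 → 45 °C; dilute aq. citric acid work-up
Reagents that add atoms: none
Why: Sonogashira coupling at the vinylogous acid chloride, then copper/amine-assisted 6-endo-dig oxa-Michael (1,6-) addition of the C1 hydroxyl to the ynenone in the same flask; the side chain is present as carboxylate, which disfavours the competing 5-exo attack, and no stereocentre is touched.

Step 13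
Reactants: 22 pinophilin G bis-TBS ether
Product: 23 pinophilin G
Conditions: HF·pyridine, THF/pyridine, 0 → 25 °C
Reagents that add atoms: none
Why: Fluoride-mediated cleavage of the two aryl silyl ethers under buffered, non-basic conditions that leave the β-acyloxy enone intact.

**Compound list**
1 | methyl propanoate | CCC(=O)OC | starting material
2 | acrolein (prop-2-enal) | C=CC=O | starting material
3 | methyl 3-hydroxy-2-methylpent-4-enoate (racemic, both diastereomers) | COC(=O)C(C)C(O)C=C | intermediate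
4 | methyl (2RS,3S)-3-hydroxy-2-methylpent-4-enoate | COC(=O)C(C)[C@@H](O)C=C | intermediate
5 | methyl (2S,3S)-2,3-dihydroxy-2-methylpent-4-enoate | COC(=O)[C@@](C)(O)[C@@H](O)C=C | intermediate
6 | methyl (2S,3S)-2,3-dihydroxy-2-methyl-3-(oxiran-2-yl)propanoate (both oxirane epimers) | COC(=O)[C@@](C)(O)[C@@H](O)C1CO1 | intermediate
7 | methyl acetoacetate | COC(=O)CC(C)=O | starting material
8 | methyl orsellinate | COC(=O)c1c(C)cc(O)cc1O | intermediate
9 | orsellinic acid | Cc1cc(O)cc(O)c1C(=O)O | intermediate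
10 | tert-butyldimethylsilyl 2,4-bis(tert-butyldimethylsilyloxy)-6-methylbenzoate | Cc1cc(O[Si](C)(C)C(C)(C)C)cc(O[Si](C)(C)C(C)(C)C)c1C(=O)O[Si](C)(C)C(C)(C)C | intermediate
11 | 2,4-bis(tert-butyldimethylsilyloxy)-6-methylbenzoyl chloride | Cc1cc(O[Si](C)(C)C(C)(C)C)cc(O[Si](C)(C)C(C)(C)C)c1C(Cl)=O | intermediate
12 | methyl (2S,3S)-3-(aroyloxy)-2-hydroxy-2-methyl-3-(oxiran-2-yl)propanoate | COC(=O)[C@@](C)(O)[C@@H](OC(=O)c1c(C)cc(O[Si](C)(C)C(C)(C)C)cc1O[Si](C)(C)C(C)(C)C)C1CO1 | intermediate
13 | cis-1,2-dichloroethene | Cl/C=C\Cl | starting material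
14 | lithium chloroacetylide | [Li]C#CCl | intermediate
15 | (1S,2S)-5-chloro-2-hydroxy-2-methyl-1-(oxiran-2-yl)-3-oxopent-4-yn-1-yl 2,4-bis(TBS-oxy)-6-methylbenzoate | ClC#CC(=O)[C@@](C)(O)[C@@H](OC(=O)c1c(C)cc(O[Si](C)(C)C(C)(C)C)cc1O[Si](C)(C)C(C)(C)C)C1CO1 | intermediate
16 | (1S,2S,6S)-5-chloro-2-hydroxy-6-(hydroxymethyl)-2-methyl-3-oxocyclohex-4-en-1-yl 2,4-bis(TBS-oxy)-6-methylbenzoate | Cc1cc(O[Si](C)(C)C(C)(C)C)cc(O[Si](C)(C)C(C)(C)C)c1C(=O)O[C@H]1[C@H](CO)C(Cl)=CC(=O)[C@@]1(C)O | intermediate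
17 | (E)-3-iodoacrylic acid | OC(=O)/C=C/I | starting material
18 | ethynyltrimethylsilane | C#C[Si](C)(C)C | starting material
19 | (E)-5-(trimethylsilyl)pent-2-en-4-ynoic acid | C[Si](C)(C)C#C/C=C/C(=O)O | intermediate
20 | (E)-pent-2-en-4-ynoic acid | C#C/C=C/C(=O)O | intermediate
21 | (1S,2S,6S)-5-[(E)-4-carboxybut-3-en-1-yn-1-yl]-2-hydroxy-6-(hydroxymethyl)-2-methyl-3-oxocyclohex-4-en-1-yl 2,4-bis(TBS-oxy)-6-methylbenzoate | Cc1cc(O[Si](C)(C)C(C)(C)C)cc(O[Si](C)(C)C(C)(C)C)c1C(=O)O[C@H]1[C@H](CO)C(C#C/C=C/C(=O)O)=CC(=O)[C@@]1(C)O | intermediate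
22 | (E)-3-[(7S,8S,8aS)-8-(aroyloxy)-7-hydroxy-7-methyl-6-oxo-6,7,8,8a-tetrahydro-1H-isochromen-3-yl]prop-2-enoic acid (pinophilin G bis-TBS ether) | Cc1cc(O[Si](C)(C)C(C)(C)C)cc(O[Si](C)(C)C(C)(C)C)c1C(=O)O[C@H]1[C@@H]2COC(/C=C/C(=O)O)=CC2=CC(=O)[C@@]1(C)O | intermediate
23 | pinophilin G, (E)-3-[(7S,8S,8aS)-8-(2,4-dihydroxy-6-methylbenzoyloxy)-7-hydroxy-7-methyl-6-oxo-6,7,8,8a-tetrahydro-1H-isochromen-3-yl]prop-2-enoic acid | Cc1cc(O)cc(O)c1C(=O)O[C@H]1[C@@H]2COC(/C=C/C(=O)O)=CC2=CC(=O)[C@@]1(C)O | target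

**Totals.** 13 steps in all; longest linear sequence 9 steps (1, 2, 3, 4, 8, 9, 10, 12, 13).

**Steps most likely to fail and fallbacks**

Step 10 (radical ring closure). Risks: ionic 5-endo closure of the α-hydroxy chloro-ynone to a furanone, reduction of the β-acyloxy radical by excess Cp2TiCl followed by elimination, or 5-exo closure. Fallback: generate the same C8a radical by a Barton-type thionocarbonate fragmentation in a tin hydride chain, with no Lewis acid or metal reductant. It sets out from 5. Acylation with 11 (as in step 8) gives methyl (2S,3S)-3-(aroyloxy)-2-hydroxy-2-methylpent-4-enoate F1. OsO4 (cat.)/N-methylmorpholine N-oxide gives methyl (2S,3S)-3-(aroyloxy)-2,4,5-trihydroxy-2-methylpentanoate F2. 1,1'-Thiocarbonyldiimidazole gives the cyclic thionocarbonate methyl (2S,3S)-3-(aroyloxy)-2-hydroxy-2-methyl-3-(2-thioxo-1,3-dioxolan-4-yl)propanoate F3. Reagent 14 (as in step 9) gives the chloro-ynone thionocarbonate F4. Bu3SnH/AIBN (benzene, 80 °C, syringe pump) cleaves the secondary C–O bond, the radical cyclises as in step 10, and the product is the S-tributylstannyl thiocarbonate of the primary alcohol F5. Aqueous KF work-up hydrolyses F5, and the route is rejoined at 16.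

Step 9 (ynone from the methyl ester). Risks: double addition, or furanone formation on work-up. Fallback: go through a Weinreb amide. It sets out from 12. LiN(OMe)Me (from MeNHOMe·HCl and n-BuLi, THF, −78 → 0 °C) gives (2S,3S)-3-(aroyloxy)-2-hydroxy-N-methoxy-N,2-dimethyl-3-(oxiran-2-yl)propanamide F6. Reagent 14 then adds once (stable chelate), and cold acidic work-up rejoins the route at 15.

Step 12 (coupling/ring-closure cascade with a free acid). Risks: incomplete or 5-exo ring closure, or interference by the carboxylate. Fallback: mask the acid and close the ring in a separate π-acid step. It sets out from 16 and 20. tert-Butyl 2,2,2-trichloroacetimidate converts 20 into tert-butyl (E)-pent-2-en-4-ynoate F7. Sonogashira coupling with 16 at 25 °C gives the isolable enynone tert-butyl ester F8. AuCl(PPh3)/AgOTf (5 mol%, CH2Cl2, 25 °C) closes the pyran by 6-endo-dig hydroalkoxylation to the tert-butyl ester of 22 F9. CF3CO2H, then HF·pyridine, removes the ester and the silyl ethers, and the route is rejoined at 23.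

Further compounds
F1 | step 10 | methyl (2S,3S)-3-(aroyloxy)-2-hydroxy-2-methylpent-4-enoate | COC(=O)[C@@](C)(O)[C@@H](OC(=O)c1c(C)cc(O[Si](C)(C)C(C)(C)C)cc1O[Si](C)(C)C(C)(C)C)C=C
F2 | step 10 | methyl (2S,3S)-3-(aroyloxy)-2,4,5-trihydroxy-2-methylpentanoate (both C4 epimers) | COC(=O)[C@@](C)(O)[C@@H](OC(=O)c1c(C)cc(O[Si](C)(C)C(C)(C)C)cc1O[Si](C)(C)C(C)(C)C)C(O)CO
F3 | step 10 | methyl (2S,3S)-3-(aroyloxy)-2-hydroxy-2-methyl-3-(2-thioxo-1,3-dioxolan-4-yl)propanoate | COC(=O)[C@@](C)(O)[C@@H](OC(=O)c1c(C)cc(O[Si](C)(C)C(C)(C)C)cc1O[Si](C)(C)C(C)(C)C)C1COC(=S)O1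
F4 | step 10 | (1S,2S)-5-chloro-2-hydroxy-2-methyl-3-oxo-1-(2-thioxo-1,3-dioxolan-4-yl)pent-4-yn-1-yl 2,4-bis(TBS-oxy)-6-methylbenzoate | ClC#CC(=O)[C@@](C)(O)[C@@H](OC(=O)c1c(C)cc(O[Si](C)(C)C(C)(C)C)cc1O[Si](C)(C)C(C)(C)C)C1COC(=S)O1
F5 | step 10 | O-alkyl S-tributylstannyl thiocarbonate of 16 (at the primary hydroxyl) | CCCC[Sn](CCCC)(CCCC)SC(=O)OC[C@@H]1C(Cl)=CC(=O)[C@@](C)(O)[C@H]1OC(=O)c1c(C)cc(O[Si](C)(C)C(C)(C)C)cc1O[Si](C)(C)C(C)(C)C
F6 | step 9 | (2S,3S)-3-(aroyloxy)-2-hydroxy-N-methoxy-N,2-dimethyl-3-(oxiran-2-yl)propanamide | CON(C)C(=O)[C@@](C)(O)[C@@H](OC(=O)c1c(C)cc(O[Si](C)(C)C(C)(C)C)cc1O[Si](C)(C)C(C)(C)C)C1CO1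
F7 | step 12 | tert-butyl (E)-pent-2-en-4-ynoate | C#C/C=C/C(=O)OC(C)(C)C
F8 | step 12 | tert-butyl ester of enynone 21 | Cc1cc(O[Si](C)(C)C(C)(C)C)cc(O[Si](C)(C)C(C)(C)C)c1C(=O)O[C@H]1[C@H](CO)C(C#C/C=C/C(=O)OC(C)(C)C)=CC(=O)[C@@]1(C)O
F9 | step 12 | tert-butyl ester of 22 | Cc1cc(O[Si](C)(C)C(C)(C)C)cc(O[Si](C)(C)C(C)(C)C)c1C(=O)O[C@H]1[C@@H]2COC(/C=C/C(=O)OC(C)(C)C)=CC2=CC(=O)[C@@]1(C)O
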